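**Retrosynthetic overview**

1. The oxirane comes from the Z-configured oxocene by catalyst-controlled epoxidation of C13=C14. The oxocane is closed by ring-closing metathesis (C13=C14) of an 8α-allyl ether that carries a 3-methylbut-3-enyl chain on C9.
2. The C8 centre (oxygen equatorial, methyl axial) comes from a C8 ketone by methylenation and radical hydration on the α face. The same ketone activates C9.
3. Key disconnection C9–C11. The feature used: C9 lies between C8 (the ring B/oxocane carbon that bears the ring oxygen, a ketone in the precursor) and a temporary carboxyl, and C13 (an oxygen-bearing oxocane carbon) is three bonds from C9. An ester oxygen on C13 therefore ties C11 to C9 through a six-membered ring C9–C11–C12–C13–O–C(=O).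
4. This spiro δ-lactone is a temporary ring. Its (S)-C13 centre, set by a ketoreductase, keeps every intermediate a single stereoisomer and makes any mirror-image bicycle a separable diastereomer. Acid then opens the lactone and removes the carboxyl as CO2.
5. Order of ring formation: rings A and B together by catalyst-controlled bromonium-induced bicyclisation of a geranylated acetoacetate (step 4), temporary δ-lactone (step 5, opened in step 6), oxocane (step 12), oxirane (step 13).

Key step: step 5

Remark on the chemistry: atoms are numbered as in the labdane skeleton (ring A C1–C5, C10; ring B C5–C10; chain C11–C15; C16 the methyl on C13; C17 the methyl on C8). The target is read as the (3S,5R,8R,9R,10S,13R,14S) isomer: 3β-Br, 5α-H, 8α-O, 9α-H, 10β-CH3, oxirane oxygen syn to the C8 methyl. In step 4 the catalyst enantiomer is assumed to be chosen as the one that delivers bromine to the face of the terminal alkene that gives the (3S) centre.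

**Step 1**
Reactants: 1 4-chlorobutan-2-one
Product: 2 (S)-4-chlorobutan-2-ol
Conditions: (S)-selective ketoreductase, NADP+ (cat.), i-PrOH, KH2PO4/K2HPO4 buffer pH 7, 30 °C
Reagents that add atoms: none
Why: Enzymatic asymmetric ketone reduction with isopropanol-driven cofactor recycling should deliver hydride to one face of the methyl ketone and set the (S)-carbinol that later anchors the tether.

**Step 2**
Reactants: 2 (S)-4-chlorobutan-2-ol; 3 2,2,6-trimethyl-4H-1,3-dioxin-4-one
Product: 5 (S)-4-chlorobutan-2-yl 3-oxobutanoate, via acetylketene 4 (not isolated)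
Conditions: xylene, 135 °C, acetone distilled off
Reagents that add atoms: none
Why: Thermal cycloreversion of the dioxinone should release acetylketene, which the secondary alcohol traps (acetoacetylation via an acylketene) without touching the primary chloride or the stereocentre.

**Step 3**
Reactants: 5 (S)-4-chlorobutan-2-yl 3-oxobutanoate; 6 geranyl bromide
Product: 7 (S)-4-chlorobutan-2-yl (6E)-7,11-dimethyl-3-oxododeca-6,10-dienoate
Conditions: NaH, THF, 0 °C; n-BuLi, 0 °C; then 6, 0 °C; AcOH quench
Reagents that add atoms: none
Why: Acetoacetate dianion γ-alkylation: the terminal carbanion should displace the allylic bromide by SN2, the primary chloride being too slow an electrophile at 0 °C to interfere.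

**Step 4**
Reactants: 7 (S)-4-chlorobutan-2-yl (6E)-7,11-dimethyl-3-oxododeca-6,10-dienoate
Product: 8 (S)-4-chlorobutan-2-yl 3β-bromo-4,4,10β-trimethyl-8-oxo-trans-decalin-9β-carboxylate (natural series; 5α-H; 9α-H)
Conditions: chiral 3,3′-diaryl-BINOL-derived N-triflyl thiophosphoramide (10 mol %), 1,3-dibromo-5,5-dimethylhydantoin (1.1 equiv), toluene/CH2Cl2, −78 °C; aq. NaHCO3; chromatography
Reagents that add atoms: 1,3-dibromo-5,5-dimethylhydantoin, CC1(C)N(Br)C(=O)N(Br)C1=O
Why: Proposed new method: the sulfur Lewis base of the chiral thiophosphoramide should take up Br+ from the hydantoin and pass it within its chiral pocket to one face of the terminal trisubstituted alkene, the most nucleophilic site of 7 while the keto ester stays in its keto form at −78 °C; the chair–chair cascade that follows is ended by the enol carbon of the β-keto ester, so that the catalyst-set C3 centre (Br equatorial) fixes C5 and C10 through the E-alkene geometry and C9 settles with its ester equatorial; the closest known reaction type is the catalytic asymmetric bromonium-induced polyene cyclisation of geranyl arenes and geranyl phenols with this catalyst class, the new element being the β-keto ester terminator, itself a proven terminator in Lewis-acid- and halonium-induced cyclisations; the remote (S)-ester centre should not interfere.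

**Step 5**
Reactants: 8 (S)-4-chlorobutan-2-yl 3β-bromo-4,4,10β-trimethyl-8-oxo-trans-decalin-9β-carboxylate
Product: 9 spiro δ-lactone of the natural series (C9 spiro-linked through C11–C12–C13(CH3)–O–C(=O); 13S; C11 on the α face)
Conditions: Cs2CO3, NaI (20 mol %), MeCN (0.02 M), 60 °C; chromatography
Reagents that add atoms: none
Why: Cs2CO3 should deprotonate C9, the only carbon flanked by the C8 ketone and the ester carbonyl, and the enolate carbon should displace the halide at C11 in an intramolecular SN2 reaction. The closest known reaction type is the intramolecular C-alkylation of β-keto ester enolates, run here through the ester tether so that a lactone results. The one ring closed is the six-membered δ-lactone C9–C11–C12–C13–O–C(=O), formed in the 6-exo-tet mode with the ester carbonyl inside the ring (an enolendo closure that is allowed at ring size six) and spiro to ring B. The new quaternary centre at C9 is controlled by the axial C10 methyl, C11 entering axially on the α face anti to it; this centre is erased again in step 6. The step needs C- over O-alkylation: closure through the ketone oxygen would require an eight-membered ring and closure through the ester carbonyl oxygen would give a ketene acetal at the cost of the C=O bond, so the carbon terminus should win, helped by in situ exchange of chloride for the softer iodide. Because C13 is a fixed (S)-centre in the new rigid ring, any lactone that stems from traces of the mirror-image bicycle left by step 4 is a diastereomer and should be lost on silica.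

**Step 6**
Reactants: 9 spiro δ-lactone of the natural series
Product: 11 3β-bromo-9β-[(3S)-3-hydroxybutyl]-4,4,10β-trimethyl-trans-decalin-8-one, via keto acid 10 (not isolated)
Conditions: 2 M H2SO4, 1,4-dioxane, 90 °C
Reagents that add atoms: none
Why: Acid-catalysed lactone hydrolysis should give a β-keto acid that loses CO2 (ketonic cleavage of a β-keto ester, which avoids the retro-Claisen opening of ring B that hydroxide would risk), and the enol is protonated under equilibrating conditions so that the C9 chain ends equatorial (β, 9α-H).

**Step 7**
Reactants: 11 3β-bromo-9β-[(3S)-3-hydroxybutyl]-4,4,10β-trimethyl-trans-decalin-8-one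
Product: 12 (2S)-4-(3β-bromo-4,4,10β-trimethyl-8-methylidene-trans-decalin-9β-yl)butan-2-ol
Conditions: MePPh3Br, KOt-Bu (excess), THF/toluene, 0 → 70 °C
Reagents that add atoms: methylenetriphenylphosphorane (made from methyltriphenylphosphonium bromide), C=P(c1ccccc1)(c1ccccc1)c1ccccc1
Why: Wittig methylenation should convert the C8 ketone into the exocyclic alkene, excess ylide tolerating the free alcohol and the base-labile C9 centre staying in its more stable equatorial arrangement.

**Step 8**
Reactants: 12 (2S)-4-(3β-bromo-4,4,10β-trimethyl-8-methylidene-trans-decalin-9β-yl)butan-2-ol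
Product: 14 3β-bromo-9β-[(3S)-3-hydroxybutyl]-4,4,8β,10β-tetramethyl-trans-decalin-8α-ol, via hydroperoxide 13 (not isolated)
Conditions: Co(acac)2 (cat.), PhSiH3, O2 (1 atm), THF, rt; then PPh3
Reagents that add atoms: dioxygen, O=O
Why: Mukaiyama hydration: hydrogen-atom transfer to the terminal carbon should give the tertiary C8 radical, which O2 traps on the α face away from the axial C10 methyl (oxygen equatorial, new C17 methyl axial), and since a radical and not a cation is formed the C13 hydroxyl cannot close a six-membered ether onto C8.

**Step 9**
Reactants: 14 3β-bromo-9β-[(3S)-3-hydroxybutyl]-4,4,8β,10β-tetramethyl-trans-decalin-8α-ol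
Product: 15 4-(3β-bromo-8α-hydroxy-4,4,8β,10β-tetramethyl-trans-decalin-9β-yl)butan-2-one
Conditions: Dess–Martin periodinane, NaHCO3, CH2Cl2, 0 °C → rt
Reagents that add atoms: none
Why: Dess–Martin oxidation should convert only the secondary C13 carbinol into the methyl ketone, the tertiary C8 alcohol being inert and the bicarbonate buffer suppressing acid-induced ketalisation between the two.

**Step 10**
Reactants: 15 4-(3β-bromo-8α-hydroxy-4,4,8β,10β-tetramethyl-trans-decalin-9β-yl)butan-2-one
Product: 16 3β-bromo-4,4,8β,10β-tetramethyl-9β-(3-methylbut-3-enyl)-trans-decalin-8α-ol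
Conditions: MePPh3Br, KOt-Bu (excess), THF, 0 °C → rt
Reagents that add atoms: methylenetriphenylphosphorane (made from methyltriphenylphosphonium bromide), C=P(c1ccccc1)(c1ccccc1)c1ccccc1
Why: Wittig methylenation of the unhindered methyl ketone should give the 1,1-disubstituted alkene C13=CH2 needed for metathesis, the tertiary alkoxide formed in the flask being a spectator.

**Step 11**
Reactants: 16 3β-bromo-4,4,8β,10β-tetramethyl-9β-(3-methylbut-3-enyl)-trans-decalin-8α-ol
Product: 17 8α-allyl ether of 16
Conditions: KH, 18-crown-6 (cat.), allyl bromide, THF, 0 → 40 °C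
Reagents that add atoms: allyl bromide, C=CCBr
Why: Williamson etherification of the potassium tertiary alkoxide with the reactive allylic bromide should form the C8–O–C15 ether, while the equatorial neopentyl C3 bromide has no anti-periplanar hydrogen and cannot undergo SN2.

**Step 12**
Reactants: 17 8α-allyl ether of 16
Product: 18 Z-oxocene (eight-membered ring O–C15H2–C14H=C13(CH3)–C12H2–C11H2 fused to ring B at C8 and C9)
Conditions: second-generation Grubbs catalyst RuCl2(=CHPh)(H2IMes)(PCy3) (10 mol %), CH2Cl2 (2 mM), 40 °C
Reagents that add atoms: none
Why: Ring-closing olefin metathesis between the allyl ether and the 1,1-disubstituted alkene should close the eight-membered ether, helped by the two chains sitting on adjacent equatorial positions of ring B next to the quaternary C8, and the ring size enforces the Z-alkene.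

**Step 13**
Reactants: 18 Z-oxocene
Product: 19 target, (3S,5R,8R,9R,10S,13R,14S)-3-bromo-8,15-epoxy-13,14-epoxylabdane
Conditions: L-fructose-derived Shi ketone (30 mol %), 2KHSO5·KHSO4·K2SO4, K2CO3, n-Bu4NHSO4, MeCN/dimethoxymethane/aq. Na2B4O7 buffer, 0 °C
Reagents that add atoms: potassium peroxymonosulfate, [K+].[O-]S(=O)(=O)OO
Why: Shi epoxidation: the chiral dioxirane transfers oxygen through a spiro transition state, and this catalyst enantiomer is chosen because, by the model for 1-substituted cycloalkenes, it should direct oxygen to the face of C13=C14 that is syn to the C8 methyl, giving the cis-fused (13R,14S)-oxirane.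

**Compound list**

1 | 4-chlorobutan-2-one | CC(=O)CCCl | starting material
2 | (S)-4-chlorobutan-2-ol | C[C@H](O)CCCl | intermediate
3 | 2,2,6-trimethyl-4H-1,3-dioxin-4-one | CC1=CC(=O)OC(C)(C)O1 | starting material
4 | acetylketene | CC(=O)C=C=O | intermediate
5 | (S)-4-chlorobutan-2-yl 3-oxobutanoate | CC(=O)CC(=O)O[C@@H](C)CCCl | intermediate
6 | geranyl bromide, (2E)-1-bromo-3,7-dimethylocta-2,6-diene | CC(C)=CCC/C(C)=C/CBr | starting material
7 | (S)-4-chlorobutan-2-yl (6E)-7,11-dimethyl-3-oxododeca-6,10-dienoate | CC(C)=CCC/C(C)=C/CCC(=O)CC(=O)O[C@@H](C)CCCl | intermediate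
8 | (S)-4-chlorobutan-2-yl 6-bromo-5,5,8a-trimethyl-2-oxodecahydronaphthalene-1-carboxylate, natural series (labdane positions 3β-Br, 5α-H, 9α-H, 10β-CH3; trans-fused) | CC1(C)[C@@H](Br)CC[C@]2(C)[C@@H](C(=O)O[C@@H](C)CCCl)C(=O)CC[C@@H]12 | intermediate
9 | spiro δ-lactone, natural series: (6S)-6-methyloxan-2-one spiro-fused through its C3 to C9 of the 3β-bromo-4,4,10β-trimethyl-8-oxo bicycle, C11 on the α face | CC1(C)[C@@H](Br)CC[C@]2(C)[C@]3(CC[C@H](C)OC3=O)C(=O)CC[C@@H]12 | intermediate
10 | 3β-bromo-9α-[(3S)-3-hydroxybutyl]-4,4,10β-trimethyl-8-oxo-trans-decalin-9β-carboxylic acid | CC1(C)[C@@H](Br)CC[C@]2(C)[C@@](CC[C@H](C)O)(C(=O)O)C(=O)CC[C@@H]12 | intermediate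
11 | 3β-bromo-9β-[(3S)-3-hydroxybutyl]-4,4,10β-trimethyl-trans-decalin-8-one (9α-H) | CC1(C)[C@@H](Br)CC[C@]2(C)[C@@H](CC[C@H](C)O)C(=O)CC[C@@H]12 | intermediate
12 | (2S)-4-(3β-bromo-4,4,10β-trimethyl-8-methylidene-trans-decalin-9β-yl)butan-2-ol | CC1(C)[C@@H](Br)CC[C@]2(C)[C@@H](CC[C@H](C)O)C(=C)CC[C@@H]12 | intermediate
13 | 8α-hydroperoxy-8β-methyl analogue of 14 | CC1(C)[C@@H](Br)CC[C@]2(C)[C@@H](CC[C@H](C)O)[C@](C)(OO)CC[C@@H]12 | intermediate
14 | 3β-bromo-9β-[(3S)-3-hydroxybutyl]-4,4,8β,10β-tetramethyl-trans-decalin-8α-ol | CC1(C)[C@@H](Br)CC[C@]2(C)[C@@H](CC[C@H](C)O)[C@](C)(O)CC[C@@H]12 | intermediate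
15 | 4-(3β-bromo-8α-hydroxy-4,4,8β,10β-tetramethyl-trans-decalin-9β-yl)butan-2-one | CC1(C)[C@@H](Br)CC[C@]2(C)[C@@H](CCC(C)=O)[C@](C)(O)CC[C@@H]12 | intermediate
16 | 3β-bromo-4,4,8β,10β-tetramethyl-9β-(3-methylbut-3-enyl)-trans-decalin-8α-ol | CC1(C)[C@@H](Br)CC[C@]2(C)[C@@H](CCC(C)=C)[C@](C)(O)CC[C@@H]12 | intermediate
17 | 8α-allyl ether of 16 | CC1(C)[C@@H](Br)CC[C@]2(C)[C@@H](CCC(C)=C)[C@](C)(OCC=C)CC[C@@H]12 | intermediate
18 | Z-oxocene: 3β-bromo tricycle with the ring O–C15H2–C14H=C13(CH3)–C12H2–C11H2 fused at C8 (O, α) and C9 (C11, β) | CC1(C)[C@@H](Br)CC[C@]2(C)[C@@H]3[C@](C)(OC/C=C(C)\CC3)CC[C@@H]12 | intermediate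
19 | (3S,5R,8R,9R,10S,13R,14S)-3-bromo-8,15-epoxy-13,14-epoxylabdane (CNP0311742.2) | CC1(C)[C@@H](Br)CC[C@]2(C)[C@H]3CC[C@@]4(C)O[C@H]4CO[C@]3(C)CC[C@@H]12 | target

**Step count and risks**

Total step count: 13. Longest linear sequence: 13 steps (1 → 19).

Steps most likely to fail:

1. Step 4 (Proposed new method). Bromine transfer to the enol of the β-keto ester, termination through the ketone oxygen, or weak facial discrimination at the terminal alkene may erode yield or enantiocontrol. The fallback gives up catalyst control and relies on known reagent-based bromonium chemistry plus separation of diastereomers through the chiral tether. It sets out from 7: Et2SBr·SbCl5Br in MeNO2 at −25 °C, which cyclises without facial preference, should give 8 mixed with an equal amount of the diastereomer of 8 with the mirror-image bicycle and the same (S)-ester F1. The unseparated pair is put through the conditions of step 5, in which F1 should close to the diastereomeric spiro δ-lactone F2. The fixed (S)-C13 centre inside the rigid lactone ring makes the two lactones diastereomers, and chromatography should remove F2. The route is rejoined at 9.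

2. Step 5 (key step). The C–C bond formation at the congested C9, next to the quaternary C10, may be outrun by O-alkylation through the ester oxygen or by loss of HCl from the chain. The fallback inverts the order of the two bonds to C9. It sets out from 5: K2CO3 in acetone at 56 °C should close the lactone on the unhindered acetoacetate carbon (the C9–C11 bond, again 6-exo-tet) to give (6S)-3-acetyl-6-methyloxan-2-one F3. Its dianion (LiN(i-Pr)2, two equivalents, THF, −78 °C) should be alkylated at the acetyl methyl by geranyl bromide 6 to give (6S)-3-[(4E)-5,9-dimethyldeca-4,8-dienoyl]-6-methyloxan-2-one F4. Et2SBr·SbCl5Br in MeNO2 at −25 °C should then close rings A and B onto the lactone enol carbon, forming the C9–C10 bond and the spiro centre in both mirror-image senses of the bicycle. This gives 9 together with the diastereomeric spiro δ-lactone F2, which chromatography removes. The route is rejoined at 9.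

3. Step 13. Facial selectivity may be poor if the substrate's own bias in the fused oxocene opposes the catalyst and oxygen is delivered to the α face. The fallback turns that bias around in two steps. It sets out from 18: N-bromosuccinimide in THF/H2O at 0 °C should form the bromonium ion on the α face and water should open it at the tertiary C13 from the β face, giving the bromohydrin with 13β-OH and 14α-Br F5. K2CO3 in MeOH should then close the oxirane by backside displacement at C14, placing the oxygen on the β face. The route is rejoined at 19.

**Further compounds**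

F1 | step 4 | diastereomer of 8 with the mirror-image bicycle (3α-Br, 5β-H, 9β-H, 10α-CH3) and the same (S)-ester | CC1(C)[C@H](Br)CC[C@@]2(C)[C@H](C(=O)O[C@@H](C)CCCl)C(=O)CC[C@H]12
F2 | step 4 | diastereomeric spiro δ-lactone (mirror-image bicycle, 13S) | CC1(C)[C@H](Br)CC[C@@]2(C)[C@@]3(CC[C@H](C)OC3=O)C(=O)CC[C@H]12
F3 | step 5 | (6S)-3-acetyl-6-methyloxan-2-one | CC(=O)C1CC[C@H](C)OC1=O
F4 | step 5 | (6S)-3-[(4E)-5,9-dimethyldeca-4,8-dienoyl]-6-methyloxan-2-one | CC(C)=CCC/C(C)=C/CCC(=O)C1CC[C@H](C)OC1=O
F5 | step 13 | bromohydrin of 18 (13β-OH, 14α-Br) | CC1(C)[C@@H](Br)CC[C@]2(C)[C@@H]3[C@](C)(OC[C@@H](Br)[C@](C)(O)CC3)CC[C@@H]12
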